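The runs come from a simulation for substances that don't exist, and the scatter is random.

Open a ledger on the substrate charged to the midnight flask and enter each part of it where the readings or a reckoning put it.

| setting | midnight | noon | flask |
|---|---|---|---|
| substrate | 0.050 M | 0.034 M | 0.050 M |
| free catalyst | 50 µM | 50 µM | 50 µM |
| remark | the very flask that is asked about, followed so far | run made earlier |  |
| time |  |  | 15 h |

- midnight (time / h: target / %): 1.00: 10.7; 2.00: 15.7; 5.00: 20.1; 12.0: 25.4
- noon (time / min: target / %): 20.0: 1.6; 40.0: 7.7; 50.0: 8.7; 80.0: 12.2

(each reading ± 1 percentage point)

- theta: at 15 h add substrate, 50.0% of the amount charged, then wait 15 h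
- gamma: at 15 h add free catalyst, 100% of the amount charged, then wait 15 h
- eta: change nothing and wait 15 h more

- additions leave the volume as it is
- a reading or a percentage of target counts all its forms, free or not

* target, in percent of the substrate first charged, at 15 h
* which option adds most target ("none" when 2 percentage points or less is all one gets) (theta / gamma / eta / none)
* target present, in percent of the substrate first charged, after theta
* target present, in percent of the substrate first charged, after gamma

1. Target: the midnight flask shows 25.4% of the charge at 12.0 h. Substrate is the limiting reagent, so I book everything in percent of it.

2. Scale: the noon run, with 0.034 M of substrate, reads 12.2% at 80.0 min. That lies between the midnight readings at 1.00 h and 2.00 h, so I let each percent of the charge behave alike in either amount.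

3. What stays nearly constant: the gain per factor of time. From 2.00 h to 5.00 h it is 4.8 percentage points per factor e, then 6.1 points, which agree within the scatter. From 2.00 h to 12.0 h taken together it is 5.4 points. I freeze this as s, the points of target gained each time the clock grows by a factor e.

4. Now: s gives 26.6% target at 15 h, which leaves 73.4% booked as not target.

5. Eta: waiting adds 3.8 points.

6. Theta: I take the added substrate to join the rest on the same clock, so the gain scales up to 6.3 points, and target reaches 32.9%.

7. Gamma: I take the fresh catalyst to restart the clock on the rest, which gains 20 points, and target reaches 46.1%. I choose gamma, because its gain is larger than the others.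

The forecast, on the ground “Catalyst is dying with time, hyperbolically”, gives 26.8%, 33% and 45.5% and picks gamma; these numbers differ from mine.

The flask gives 26.9%, 33.4% after theta and 43.4% after gamma, so my gamma entry stands 2.7 points high. Gamma adds 17 points, theta 6.5 points and eta 3.3 points.

    2 free catalyst → spent catalyst (k = 1400 M⁻¹ min⁻¹)
    substrate → intermediate (k = 0.0270 min⁻¹)
    free catalyst + intermediate → free catalyst + target (k = 510 M⁻¹ min⁻¹)
    crystals ⇌ target, rate k4*(cs4 - [target]) while solid is left; crystals form when [target] > cs4 (solubility = 32.0 mM, k = 2.00 min⁻¹)
    substrate → uncatalysed product (k = 0.0220 min⁻¹)

In the midnight flask the first half-life of free catalyst by its own pairing, 0.119 h, is shorter than the 0.45 h half-life of intermediate with catalyst as charged, and at 15 h the books close on 26.9% target, 44.9% uncatalysed product and 28.2% intermediate. Between 7.50 h and 15.0 h free catalyst falls from 1.56% to 0.787% and intermediate from 31.9% to 28.2%, and the constants with that last amount give s as 5.1 points. Read at 6.0 h, the same flask should by my s hold 21.7% target, and it holds 21.9%.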